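**Structure check.** The lactate carbon is (R). The dioxane carbon bearing CO2H and the one bearing the aryl group are both (S), which places CO2H and aryl cis. The CO2H carbon sits on the ring oxygen meta to the propenoate chain, the aryl carbon on the para oxygen. "Allyl" means prop-2-en-1-yl throughout.

## Retrosynthetic overview

1. Target 13 ⇐ penta-allyl compound 12 by one global Pd(0) deallylation (two esters, three aryl ethers).
2. 12 ⇐ o-quinone 11 (from the intact caffeoyl lactate 8) + (Z)-caffeate 10, by a late-stage, catalyst-controlled inverse-demand hetero-Diels–Alder reaction that copies the presumed quinone/caffeic acid biogenesis; it makes the dioxane ring and both its stereocentres (cis from Z).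
3. 8 ⇐ (S)-aryl lactate 6 + unprotected caffeic acid 7 (Mitsunobu, inversion to R); 6 ⇐ methyl (S)-glycidate 3 + the aryl Grignard from 1.
4. 10 ⇐ caffeic acid 7 by tri-allylation and E→Z photoisomerisation.
5. Ring order: the three benzene rings are bought; the 1,4-dioxane ring is the only ring formed (step 7).

Assumption: the sense of induction of the Cu–box catalyst in step 7 cannot be predicted with confidence; whichever ligand enantiomer gives mainly the (2S,3S) adduct is taken (the two cis adducts are diastereomers, so the ratio is read directly by HPLC).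

## Route

Step 1
Reactants: 1 4-bromo-2-methoxyphenol
Product: 2 1-(allyloxy)-4-bromo-2-methoxybenzene
Conditions: allyl bromide (1.2 equiv), K2CO3 (1.5 equiv), acetone, reflux
Reagents that add atoms: allyl bromide, C=CCBr
Why: Williamson ether synthesis on the phenoxide; the allyl ether survives the Grignard and Mitsunobu steps and leaves with the other allyl groups in step 8.

Step 2
Reactants: 2 1-(allyloxy)-4-bromo-2-methoxybenzene; 3 methyl (2S)-oxirane-2-carboxylate (methyl (S)-glycidate)
Product: 5 methyl (2S)-3-[4-(allyloxy)-3-methoxyphenyl]-2-hydroxypropanoate, via aryl Grignard reagent 4 (not isolated)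
Conditions: Mg, THF, 40 °C; then CuI (10 mol%), 3 (0.75 equiv), THF, −40 → −20 °C; 1 M HCl quench, 0 °C
Reagents that add atoms: none
Why: Copper-catalysed Grignard opening of the epoxide at its unsubstituted CH2 (SN2) outruns ester addition and attack on the allyl ether at −40 °C; the stereocentre is not touched, so (S) is carried over from 3.

Step 3
Reactants: 5 methyl (2S)-3-[4-(allyloxy)-3-methoxyphenyl]-2-hydroxypropanoate
Product: 6 allyl (2S)-3-[4-(allyloxy)-3-methoxyphenyl]-2-hydroxypropanoate
Conditions: allyl alcohol (solvent), Ti(Oi-Pr)4 (10 mol%), 85 °C, MeOH distilled off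
Reagents that add atoms: allyl alcohol, C=CCO
Why: Titanate-catalysed transesterification, helped by chelation of the α-hydroxy ester, is non-basic and leaves the stereocentre alone; it gives an ester that can be removed at the end without hydrolysis.

Step 4
Reactants: 6 allyl (2S)-3-[4-(allyloxy)-3-methoxyphenyl]-2-hydroxypropanoate; 7 caffeic acid, (2E)-3-(3,4-dihydroxyphenyl)prop-2-enoic acid
Product: 8 allyl (2R)-3-[4-(allyloxy)-3-methoxyphenyl]-2-{[(2E)-3-(3,4-dihydroxyphenyl)prop-2-enoyl]oxy}propanoate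
Conditions: PPh3 (1.3 equiv), DIAD (1.3 equiv), THF, 0 °C → rt
Reagents that add atoms: none
Why: Mitsunobu esterification; the carboxylic acid (pKa about 4.5) is taken as pronucleophile in preference to the catechol OH groups (pKa about 9–10), and SN2 displacement of the alkoxyphosphonium inverts the lactate centre from (S) to the required (R).

Step 5
Reactants: 7 caffeic acid
Product: 9 allyl (2E)-3-[3,4-bis(allyloxy)phenyl]prop-2-enoate
Conditions: allyl bromide (3.6 equiv), K2CO3 (4 equiv), DMF, 40 °C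
Reagents that add atoms: allyl bromide, C=CCBr
Why: One-pot O-alkylation of the carboxylate and both phenoxides (Williamson-type) removes every oxidisable OH from the future dienophile.

Step 6
Reactants: 9 allyl (2E)-3-[3,4-bis(allyloxy)phenyl]prop-2-enoate
Product: 10 allyl (2Z)-3-[3,4-bis(allyloxy)phenyl]prop-2-enoate
Conditions: fac-Ir(ppy)3 (1 mol%), blue LEDs (450 nm), degassed MeCN, rt; SiO2, E isomer recycled
Reagents that add atoms: none
Why: Triplet-sensitised contra-thermodynamic E→Z photoisomerisation; the planar E-cinnamate accepts triplet energy from the sensitiser while the twisted Z isomer has a higher triplet energy and accumulates, and the isolated allyl alkenes are not excited.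

Step 7
Reactants: 8 allyl (2R)-3-[4-(allyloxy)-3-methoxyphenyl]-2-{[(2E)-3-(3,4-dihydroxyphenyl)prop-2-enoyl]oxy}propanoate; 10 allyl (2Z)-3-[3,4-bis(allyloxy)phenyl]prop-2-enoate
Product: 12 allyl (2R)-3-[4-(allyloxy)-3-methoxyphenyl]-2-{[(2E)-3-{(2S,3S)-3-[(allyloxy)carbonyl]-2-[3,4-bis(allyloxy)phenyl]-2,3-dihydro-1,4-benzodioxin-6-yl}prop-2-enoyl]oxy}propanoate, via o-quinone 11 (not isolated)
Conditions: Ag2O (1.5 equiv), 4 Å MS, CH2Cl2, −20 °C, dark, cold filtration; then 10 (2.5 equiv), [Cu(t-Bu-box)](SbF6)2 (20 mol%, its enantiomer chosen for the (2S,3S) adduct), CH2Cl2, −60 → −30 °C, dark; SiO2, then prep. HPLC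
Reagents that add atoms: none
Why: Proposed new method: quinone 11, chelated through both carbonyl oxygens to the square-planar Cu(II)–box Lewis acid (in-plane lone pairs bound, π faces free), reacts as an electron-poor oxa-diene with the aryl-activated Z-alkene of 10 in an inverse-electron-demand hetero-Diels–Alder reaction; the nucleophilic α-carbon of the cinnamate bonds to the quinone oxygen meta to the acrylate (the developing negative charge then sits on the para oxygen, conjugated with the acrylate) and the benzylic carbon bonds to the para oxygen, both C–O bonds form on one alkene face so the Z geometry becomes the cis-2,3 relationship, and the C2-symmetric ligand is relied on to let only one alkene face stack over the chelate and so give (2S,3S) over (2R,3R); the closest known reaction types are the thermal o-quinone/styrene [4+2] route to 1,4-benzodioxanes and Cu(II)–bis(oxazoline)-catalysed inverse-demand hetero-Diels–Alder reactions of chelating oxa-dienes (unsaturated α-keto esters or acyl phosphonates) with electron-rich alkenes.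

Step 8
Reactants: 12 allyl (2R)-3-[4-(allyloxy)-3-methoxyphenyl]-2-{[(2E)-3-{(2S,3S)-3-[(allyloxy)carbonyl]-2-[3,4-bis(allyloxy)phenyl]-2,3-dihydro-1,4-benzodioxin-6-yl}prop-2-enoyl]oxy}propanoate
Product: 13 (2R)-2-{[(2E)-3-[(2S,3S)-3-carboxy-2-(3,4-dihydroxyphenyl)-2,3-dihydro-1,4-benzodioxin-6-yl]prop-2-enoyl]oxy}-3-(4-hydroxy-3-methoxyphenyl)propanoic acid
Conditions: Pd(PPh3)4 (10 mol%), morpholine (15 equiv), degassed THF, rt, Ar; dilute HCl to pH 2–3; reversed-phase chromatography
Reagents that add atoms: none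
Why: Tsuji–Trost-type Pd(0) deallylation with morpholine as allyl acceptor removes all five allyl groups without hydrolysis or strong base, so the cinnamate ester and the epimerisable cis C–H next to the carboxyl (a non-enolisable carboxylate once the fast ester cleavage has occurred) are kept.

## Compound list

1 | 4-bromo-2-methoxyphenol | COc1cc(Br)ccc1O | starting material
2 | 1-(allyloxy)-4-bromo-2-methoxybenzene | C=CCOc1ccc(Br)cc1OC | intermediate
3 | methyl (2S)-oxirane-2-carboxylate | COC(=O)[C@@H]1CO1 | starting material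
4 | [4-(allyloxy)-3-methoxyphenyl]magnesium bromide | C=CCOc1ccc([Mg]Br)cc1OC | intermediate
5 | methyl (2S)-3-[4-(allyloxy)-3-methoxyphenyl]-2-hydroxypropanoate | C=CCOc1ccc(C[C@H](O)C(=O)OC)cc1OC | intermediate
6 | allyl (2S)-3-[4-(allyloxy)-3-methoxyphenyl]-2-hydroxypropanoate | C=CCOc1ccc(C[C@H](O)C(=O)OCC=C)cc1OC | intermediate
7 | caffeic acid, (2E)-3-(3,4-dihydroxyphenyl)prop-2-enoic acid | OC(=O)/C=C/c1ccc(O)c(O)c1 | starting material
8 | allyl (2R)-3-[4-(allyloxy)-3-methoxyphenyl]-2-{[(2E)-3-(3,4-dihydroxyphenyl)prop-2-enoyl]oxy}propanoate | C=CCOc1ccc(C[C@@H](OC(=O)/C=C/c2ccc(O)c(O)c2)C(=O)OCC=C)cc1OC | intermediate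
9 | allyl (2E)-3-[3,4-bis(allyloxy)phenyl]prop-2-enoate | C=CCOC(=O)/C=C/c1ccc(OCC=C)c(OCC=C)c1 | intermediate
10 | allyl (2Z)-3-[3,4-bis(allyloxy)phenyl]prop-2-enoate | C=CCOC(=O)/C=C\c1ccc(OCC=C)c(OCC=C)c1 | intermediate
11 | allyl (2R)-3-[4-(allyloxy)-3-methoxyphenyl]-2-{[(2E)-3-(3,4-dioxocyclohexa-1,5-dien-1-yl)prop-2-enoyl]oxy}propanoate | C=CCOc1ccc(C[C@@H](OC(=O)/C=C/C2=CC(=O)C(=O)C=C2)C(=O)OCC=C)cc1OC | intermediate
12 | allyl (2R)-3-[4-(allyloxy)-3-methoxyphenyl]-2-{[(2E)-3-{(2S,3S)-3-[(allyloxy)carbonyl]-2-[3,4-bis(allyloxy)phenyl]-2,3-dihydro-1,4-benzodioxin-6-yl}prop-2-enoyl]oxy}propanoate (cis dioxane) | C=CCOc1ccc(C[C@@H](OC(=O)/C=C/c2ccc3c(c2)O[C@H](C(=O)OCC=C)[C@H](c2ccc(OCC=C)c(OCC=C)c2)O3)C(=O)OCC=C)cc1OC | intermediate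
13 | (2R)-2-{[(2E)-3-[(2S,3S)-3-carboxy-2-(3,4-dihydroxyphenyl)-2,3-dihydro-1,4-benzodioxin-6-yl]prop-2-enoyl]oxy}-3-(4-hydroxy-3-methoxyphenyl)propanoic acid (CNP0249420.1) | COc1cc(C[C@@H](OC(=O)/C=C/c2ccc3c(c2)O[C@H](C(=O)O)[C@H](c2ccc(O)c(O)c2)O3)C(=O)O)ccc1O | target

## Step count and risk

Total steps: 8. Longest linear sequence: 6 steps (1, 2, 3, 4, 7, 8); steps 5 and 6 form the second branch.

Steps most likely to fail:

**Step 7 (quinone hetero-Diels–Alder).** The Z-cinnamate may be too electron-poor for the quinone, a stepwise ionic pathway may erode cis to trans, and the facial control is unproven. The fallback keeps the quinone cycloaddition but uses a more electron-rich Z-dienophile at the alcohol oxidation level. It sets out from 10, which is reduced with DIBAL-H (CH2Cl2, −78 °C) to (2Z)-3-[3,4-bis(allyloxy)phenyl]prop-2-en-1-ol F1. F1 is combined with quinone 11, generated from 8 as in step 7 (toluene, 0 °C → rt, with or without the Cu–box catalyst), to give the cis hydroxymethyl adduct allyl (2R)-3-[4-(allyloxy)-3-methoxyphenyl]-2-{[(2E)-3-{(2S,3R)-2-[3,4-bis(allyloxy)phenyl]-3-(hydroxymethyl)-2,3-dihydro-1,4-benzodioxin-6-yl}prop-2-enoyl]oxy}propanoate F2. The other cis diastereomer is removed by preparative HPLC, which is possible because the lactate centre makes the two adducts diastereomers. The primary alcohol is oxidised with TEMPO/PhI(OAc)2 in MeCN–H2O to the tetra-allyl acid allyl (2R)-3-[4-(allyloxy)-3-methoxyphenyl]-2-{[(2E)-3-{(2S,3S)-2-[3,4-bis(allyloxy)phenyl]-3-carboxy-2,3-dihydro-1,4-benzodioxin-6-yl}prop-2-enoyl]oxy}propanoate F3. Deallylation of F3 under the conditions of step 8 brings the fallback back to the route at 13.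

**Step 4 (Mitsunobu with unprotected caffeic acid).** Catechol O-alkylation or elimination to the cinnamate may compete. The fallback replaces the redox condensation by a sulfonate displacement. It sets out from 6, which is converted with Tf2O and 2,6-lutidine (CH2Cl2, −78 °C) into allyl (2S)-3-[4-(allyloxy)-3-methoxyphenyl]-2-{[(trifluoromethyl)sulfonyl]oxy}propanoate F4. F4 is displaced in DMF at −20 °C → rt by the mono-potassium carboxylate of 7 (KHCO3, 1 equiv, so only the carboxyl is ionised) in an SN2 reaction with inversion, and the fallback rejoins the route at 8.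

**Step 8 (five-fold deallylation).** Aryl allyl ether cleavage may be slow, and the freed electron-rich phenols may be C-allylated by π-allyl palladium. The fallback removes the ethers by isomerisation and hydrolysis instead. It sets out from 12: Pd(PPh3)4 (2 mol%) with morpholine (2.2 equiv) in THF at 0 °C for a short time cleaves only the two allyl esters and gives (2R)-3-[4-(allyloxy)-3-methoxyphenyl]-2-{[(2E)-3-{(2S,3S)-2-[3,4-bis(allyloxy)phenyl]-3-carboxy-2,3-dihydro-1,4-benzodioxin-6-yl}prop-2-enoyl]oxy}propanoic acid F5. H2-activated [Ir(cod)(PMePh2)2]PF6 in THF at rt then isomerises the three aryl allyl ethers to give (2R)-3-[3-methoxy-4-(prop-1-en-1-yloxy)phenyl]-2-{[(2E)-3-{(2S,3S)-2-[3,4-bis(prop-1-en-1-yloxy)phenyl]-3-carboxy-2,3-dihydro-1,4-benzodioxin-6-yl}prop-2-enoyl]oxy}propanoic acid F6 (enol ether geometry mixed). Hydrolysis with 0.1 M HCl in acetone–water at rt brings the fallback back to the route at 13.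

## Further compounds

F1 | step 7 | (2Z)-3-[3,4-bis(allyloxy)phenyl]prop-2-en-1-ol | OC/C=C\c1ccc(OCC=C)c(OCC=C)c1
F2 | step 7 | allyl (2R)-3-[4-(allyloxy)-3-methoxyphenyl]-2-{[(2E)-3-{(2S,3R)-2-[3,4-bis(allyloxy)phenyl]-3-(hydroxymethyl)-2,3-dihydro-1,4-benzodioxin-6-yl}prop-2-enoyl]oxy}propanoate | C=CCOc1ccc(C[C@@H](OC(=O)/C=C/c2ccc3c(c2)O[C@H](CO)[C@H](c2ccc(OCC=C)c(OCC=C)c2)O3)C(=O)OCC=C)cc1OC
F3 | step 7 | allyl (2R)-3-[4-(allyloxy)-3-methoxyphenyl]-2-{[(2E)-3-{(2S,3S)-2-[3,4-bis(allyloxy)phenyl]-3-carboxy-2,3-dihydro-1,4-benzodioxin-6-yl}prop-2-enoyl]oxy}propanoate | C=CCOc1ccc(C[C@@H](OC(=O)/C=C/c2ccc3c(c2)O[C@H](C(=O)O)[C@H](c2ccc(OCC=C)c(OCC=C)c2)O3)C(=O)OCC=C)cc1OC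
F4 | step 4 | allyl (2S)-3-[4-(allyloxy)-3-methoxyphenyl]-2-{[(trifluoromethyl)sulfonyl]oxy}propanoate | C=CCOc1ccc(C[C@H](OS(=O)(=O)C(F)(F)F)C(=O)OCC=C)cc1OC
F5 | step 8 | (2R)-3-[4-(allyloxy)-3-methoxyphenyl]-2-{[(2E)-3-{(2S,3S)-2-[3,4-bis(allyloxy)phenyl]-3-carboxy-2,3-dihydro-1,4-benzodioxin-6-yl}prop-2-enoyl]oxy}propanoic acid | C=CCOc1ccc(C[C@@H](OC(=O)/C=C/c2ccc3c(c2)O[C@H](C(=O)O)[C@H](c2ccc(OCC=C)c(OCC=C)c2)O3)C(=O)O)cc1OC
F6 | step 8 | (2R)-3-[3-methoxy-4-(prop-1-en-1-yloxy)phenyl]-2-{[(2E)-3-{(2S,3S)-2-[3,4-bis(prop-1-en-1-yloxy)phenyl]-3-carboxy-2,3-dihydro-1,4-benzodioxin-6-yl}prop-2-enoyl]oxy}propanoic acid | CC=COc1ccc(C[C@@H](OC(=O)/C=C/c2ccc3c(c2)O[C@H](C(=O)O)[C@H](c2ccc(OC=CC)c(OC=CC)c2)O3)C(=O)O)cc1OC
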